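**Retrosynthetic overview** (eremophilane locants: C4 = CO2H carbon, C5 = quaternary CH3 carbon, C8 = ketone, C9=C10 = enone alkene, C1 = acyloxy carbon, C7 = acrolein-bearing carbon)
1. Target ⇒ C7 acetaldehyde arm (α-methylenation last) ⇒ C7-allyl enone; C1 ester ⇒ 1β-hydroxy enone + (2E,4R)-2,4-dimethyloct-2-enoic acid.
2. 1β-Hydroxy enone ⇒ γ-oxidation (vinylogous Rubottom) of a bicyclic 8-silyloxy-1(10),8-diene.
3. Bicyclic diene ⇒ acyclic dienyne: one Ru-carbene ene–yne–ene cascade closes ring A first (C1=C10) and ring B second (C8=C9, onto a silyl enol ether) in the same operation.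
4. Dienyne ⇒ alkynyl keto acid ⇒ trisubstituted γ-butyrolactone (lactone C=O becomes the alkyne; C4 by asymmetric conjugate addition, C5 by two lactone enolate alkylations) ⇒ furan-2(5H)-one.

Convention: α/β refer to the decalin faces, β being the face of the angular methyl; the C-locants above are used throughout.

**Step 1**
Reactants: 1 furan-2(5H)-one; 2 but-3-en-1-ylmagnesium bromide
Product: 3 (S)-4-(but-3-en-1-yl)dihydrofuran-2(3H)-one
Conditions: CuBr·SMe2 (5 mol %), Tol-BINAP (6 mol %; the antipode that gives the 4S lactone), t-BuOMe, −78 °C; NH4Cl aq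
Reagents that add atoms: none
Why: Copper-catalysed asymmetric conjugate addition of the Grignard reagent to the butenolide, the Tol-BINAP–copper complex selecting the face of the β-carbon and thereby setting the C4 stereocentre (S).

**Step 2**
Reactants: 3 (S)-4-(but-3-en-1-yl)dihydrofuran-2(3H)-one; 4 2-(2-bromoethyl)-2-methyl-1,3-dioxolane
Product: 5 (3S,4S)-4-(but-3-en-1-yl)-3-[2-(2-methyl-1,3-dioxolan-2-yl)ethyl]dihydrofuran-2(3H)-one
Conditions: LiN(i-Pr)2, THF, −78 °C; then 4, DMPU, Bu4NI (cat.), −78 → −20 °C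
Reagents that add atoms: none
Why: SN2 alkylation of the lactone lithium enolate by the primary bromide brings in the ketal-masked 3-oxobutyl arm trans to the butenyl group, at a centre that is planarised again in step 3.

**Step 3**
Reactants: 5 (3S,4S)-4-(but-3-en-1-yl)-3-[2-(2-methyl-1,3-dioxolan-2-yl)ethyl]dihydrofuran-2(3H)-one
Product: 6 (3R,4S)-4-(but-3-en-1-yl)-3-methyl-3-[2-(2-methyl-1,3-dioxolan-2-yl)ethyl]dihydrofuran-2(3H)-one
Conditions: LiN(i-Pr)2, THF, −78 °C; MeI, −78 → −40 °C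
Reagents that add atoms: iodomethane, CI
Why: Diastereoselective lactone enolate alkylation in which iodomethane attacks the face opposite the neighbouring butenyl group, so the quaternary centre C5 (R, methyl trans to butenyl) is set under cyclic 1,2-control.

**Step 4**
Reactants: 6 (3R,4S)-4-(but-3-en-1-yl)-3-methyl-3-[2-(2-methyl-1,3-dioxolan-2-yl)ethyl]dihydrofuran-2(3H)-one
Product: 8 (2S,3R)-2-(but-3-en-1-yl)-3-ethynyl-3-methyl-5-(2-methyl-1,3-dioxolan-2-yl)pentan-1-ol, via lactol 7 (not isolated)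
Conditions: i-Bu2AlH, CH2Cl2, −78 °C; then MeOH, K2CO3, dimethyl (1-diazo-2-oxopropyl)phosphonate, −78 °C → rt
Reagents that add atoms: dimethyl (1-diazo-2-oxopropyl)phosphonate, CC(=O)C(=[N+]=[N-])P(=O)(OC)OC
Why: Half-reduction of the lactone to the lactol and Ohira–Bestmann (Seyferth–Gilbert) homologation of its open hydroxy aldehyde form turn the lactone carbonyl into the terminal alkyne and free the primary alcohol without touching either stereocentre.

**Step 5**
Reactants: 8 (2S,3R)-2-(but-3-en-1-yl)-3-ethynyl-3-methyl-5-(2-methyl-1,3-dioxolan-2-yl)pentan-1-ol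
Product: 9 (2S,3R)-2-(but-3-en-1-yl)-3-ethynyl-3-methyl-6-oxoheptanoic acid
Conditions: CrO3, H2SO4, acetone–H2O, 0 °C
Reagents that add atoms: chromium trioxide, O=[Cr](=O)=O; water, O
Why: Jones oxidation takes the primary alcohol to the carboxylic acid while the aqueous acid hydrolyses the dioxolane to the methyl ketone in the same operation, the hindered C4–H next to the quaternary carbon not epimerising.

**Step 6**
Reactants: 9 (2S,3R)-2-(but-3-en-1-yl)-3-ethynyl-3-methyl-6-oxoheptanoic acid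
Product: 10 tert-butyl (2S,3R)-2-(but-3-en-1-yl)-3-ethynyl-3-methyl-6-oxoheptanoate
Conditions: t-BuOC(=NH)CCl3, BF3·OEt2 (cat.), CH2Cl2–cyclohexane, rt
Reagents that add atoms: tert-butyl 2,2,2-trichloroacetimidate, CC(C)(C)OC(=N)C(Cl)(Cl)Cl
Why: Acid-catalysed O-tert-butylation of the hindered acid by the trichloroacetimidate (tert-butyl cation transfer) protects the carboxyl for the base and acylation steps ahead.

**Step 7**
Reactants: 10 tert-butyl (2S,3R)-2-(but-3-en-1-yl)-3-ethynyl-3-methyl-6-oxoheptanoate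
Product: 11 tert-butyl (2S,3R)-2-(but-3-en-1-yl)-6-[(tert-butyldimethylsilyl)oxy]-3-ethynyl-3-methylhept-6-enoate
Conditions: KN(SiMe3)2, THF, −78 °C; t-BuMe2SiCl, −78 °C
Reagents that add atoms: tert-butyldimethylsilyl chloride, CC(C)(C)[Si](C)(C)Cl
Why: Kinetic enolisation of the methyl ketone on its methyl side followed by O-silylation gives the terminal silyl enol ether, the silylamide base being too weak to metalate the alkyne C–H or the hindered ester α-C–H.

**Step 8**
Reactants: 11 tert-butyl (2S,3R)-2-(but-3-en-1-yl)-6-[(tert-butyldimethylsilyl)oxy]-3-ethynyl-3-methylhept-6-enoate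
Product: 12 tert-butyl (1S,8aR)-6-[(tert-butyldimethylsilyl)oxy]-8a-methyl-1,2,3,7,8,8a-hexahydronaphthalene-1-carboxylate
Conditions: second-generation Grubbs catalyst RuCl2(=CHPh)(H2IMes)(PCy3) (7 mol %), toluene (5 mM), 80 °C, Ar
Reagents that add atoms: none
Why: Proposed new method: the ruthenium alkylidene formed at the monosubstituted olefin closes ring A by exo ene–yne metathesis onto the alkyne, and the conjugated vinylcarbene so formed closes ring B by ring-closing metathesis onto the silyl enol ether with loss of ethene, so both carbocycles and the 8-silyloxy-1(10),8-diene arise in one operation with C4 and C5 untouched; the closest known reaction types are Grubbs dienyne ring-closing metathesis and ring-closing metathesis of silyl enol ethers.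

**Step 9**
Reactants: 12 tert-butyl (1S,8aR)-6-[(tert-butyldimethylsilyl)oxy]-8a-methyl-1,2,3,7,8,8a-hexahydronaphthalene-1-carboxylate
Product: 13 tert-butyl (1S,4R,8aR)-4-hydroxy-8a-methyl-6-oxo-1,2,3,4,6,7,8,8a-octahydronaphthalene-1-carboxylate
Conditions: m-CPBA, NaHCO3, CH2Cl2, −20 °C; then 1 M HCl, THF, 0 °C
Reagents that add atoms: 3-chloroperoxybenzoic acid, OOC(=O)c1cccc(Cl)c1
Why: Vinylogous Rubottom oxidation in which the peracid attacks the γ-terminus C1 of the silyl dienol ether axially on the face of the angular methyl (the course of the 6β-hydroxylation of steroidal 3,5-dienol ethers), setting C1 (R, 1β-OH), and acid work-up removes silicon to leave the conjugated enone.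

**Step 10**
Reactants: 14 (S)-3-bromo-2-methylpropan-1-ol; 15 propylmagnesium chloride
Product: 16 (R)-2-methylhexan-1-ol
Conditions: 15 (2.2 equiv), Li2CuCl4 (3 mol %), THF, −78 → 0 °C
Reagents that add atoms: none
Why: Copper-catalysed Kochi-type sp3–sp3 cross-coupling of the Grignard reagent with the primary bromide after deprotonation of the hydroxyl, the stereocentre being a spectator whose descriptor changes from S to R only through the priority rules.

**Step 11**
Reactants: 16 (R)-2-methylhexan-1-ol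
Product: 18 ethyl (2E,4R)-2,4-dimethyloct-2-enoate, via aldehyde 17 (not isolated)
Conditions: TEMPO (10 mol %), PhI(OAc)2, CH2Cl2, rt; then Ph3P=C(CH3)CO2Et, rt
Reagents that add atoms: ethyl 2-(triphenyl-λ5-phosphanylidene)propanoate, CCOC(=O)C(C)=P(c1ccccc1)(c1ccccc1)c1ccccc1
Why: TEMPO/PhI(OAc)2 oxidation to the α-branched aldehyde followed in the same flask by Wittig olefination with the stabilised ylide, which gives the E trisubstituted enoate without epimerising the adjacent stereocentre.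

**Step 12**
Reactants: 18 ethyl (2E,4R)-2,4-dimethyloct-2-enoate
Product: 19 (2E,4R)-2,4-dimethyloct-2-enoic acid
Conditions: LiOH, THF–MeOH–H2O, 40 °C; then 1 M HCl
Reagents that add atoms: lithium hydroxide, [Li+].[OH-]
Why: Saponification of the ethyl ester (acyl substitution by hydroxide) with the remote stereocentre and the E-alkene untouched.

**Step 13**
Reactants: 13 tert-butyl (1S,4R,8aR)-4-hydroxy-8a-methyl-6-oxo-1,2,3,4,6,7,8,8a-octahydronaphthalene-1-carboxylate; 19 (2E,4R)-2,4-dimethyloct-2-enoic acid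
Product: 21 tert-butyl (1S,4R,8aR)-4-{[(2E,4R)-2,4-dimethyloct-2-enoyl]oxy}-8a-methyl-6-oxo-1,2,3,4,6,7,8,8a-octahydronaphthalene-1-carboxylate, via mixed anhydride 20 (not isolated)
Conditions: 19, 2,4,6-Cl3C6H2COCl, Et3N, THF, rt; then 13, DMAP, toluene, 40 °C
Reagents that add atoms: none
Why: Yamaguchi esterification in which the mixed anhydride transfers the enoyl group to the hindered axial allylic alcohol under DMAP catalysis with retention at C1.

**Step 14**
Reactants: 21 tert-butyl (1S,4R,8aR)-4-{[(2E,4R)-2,4-dimethyloct-2-enoyl]oxy}-8a-methyl-6-oxo-1,2,3,4,6,7,8,8a-octahydronaphthalene-1-carboxylate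
Product: 22 tert-butyl (1S,4R,7R,8aR)-4-{[(2E,4R)-2,4-dimethyloct-2-enoyl]oxy}-8a-methyl-6-oxo-7-(prop-2-en-1-yl)-1,2,3,4,6,7,8,8a-octahydronaphthalene-1-carboxylate
Conditions: LiN(SiMe3)2, THF, −78 °C; allyl bromide, −78 → −40 °C
Reagents that add atoms: allyl bromide, C=CCBr
Why: Kinetic α′-deprotonation of the enone gives the cross-conjugated lithium enolate whose SN2 allylation occurs anti to the angular methyl, placing the allyl group equatorial at C7 (R, 7α), which is also the thermodynamically favoured epimer of this enolisable centre.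

**Step 15**
Reactants: 22 tert-butyl (1S,4R,7R,8aR)-4-{[(2E,4R)-2,4-dimethyloct-2-enoyl]oxy}-8a-methyl-6-oxo-7-(prop-2-en-1-yl)-1,2,3,4,6,7,8,8a-octahydronaphthalene-1-carboxylate
Product: 23 (1S,4R,7R,8aR)-4-{[(2E,4R)-2,4-dimethyloct-2-enoyl]oxy}-8a-methyl-6-oxo-7-(prop-2-en-1-yl)-1,2,3,4,6,7,8,8a-octahydronaphthalene-1-carboxylic acid
Conditions: CF3CO2H–CH2Cl2 (1:4), 0 °C
Reagents that add atoms: none
Why: Acidolysis of the tert-butyl ester (E1 loss of 2-methylpropene) frees the C15 acid before any aldehyde is present, the enone, allylic ester and terminal alkene being stable to cold CF3CO2H.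

**Step 16**
Reactants: 23 (1S,4R,7R,8aR)-4-{[(2E,4R)-2,4-dimethyloct-2-enoyl]oxy}-8a-methyl-6-oxo-7-(prop-2-en-1-yl)-1,2,3,4,6,7,8,8a-octahydronaphthalene-1-carboxylic acid
Product: 24 (1S,4R,7S,8aR)-4-{[(2E,4R)-2,4-dimethyloct-2-enoyl]oxy}-8a-methyl-6-oxo-7-(2-oxoethyl)-1,2,3,4,6,7,8,8a-octahydronaphthalene-1-carboxylic acid
Conditions: OsO4 (2 mol %), NaIO4, 2,6-lutidine, dioxane–H2O (3:1), rt
Reagents that add atoms: osmium tetroxide, O=[Os](=O)(=O)=O; sodium periodate, [Na+].[O-]I(=O)(=O)=O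
Why: Lemieux–Johnson oxidative cleavage, OsO4 dihydroxylating only the electron-rich monosubstituted alkene (the enone and enoate C=C bonds are electron-poor and trisubstituted) and periodate cleaving the diol to the aldehyde.

**Step 17**
Reactants: 24 (1S,4R,7S,8aR)-4-{[(2E,4R)-2,4-dimethyloct-2-enoyl]oxy}-8a-methyl-6-oxo-7-(2-oxoethyl)-1,2,3,4,6,7,8,8a-octahydronaphthalene-1-carboxylic acid
Product: 25 (1S,4R,7S,8aR)-4-{[(2E,4R)-2,4-dimethyloct-2-enoyl]oxy}-8a-methyl-6-oxo-7-(3-oxoprop-1-en-2-yl)-1,2,3,4,6,7,8,8a-octahydronaphthalene-1-carboxylic acid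
Conditions: CH2O (37% aq), pyrrolidine (10 mol %), EtCO2H (10 mol %), i-PrOH, 45 °C
Reagents that add atoms: formaldehyde, C=O
Why: Amine-catalysed α-methylenation of the aldehyde (Mannich condensation with formaldehyde, then elimination) builds the 2-substituted acrolein under mild buffered conditions, C7 staying in its thermodynamically preferred equatorial (S) configuration.

**Compound list**
1 | furan-2(5H)-one | O=C1OCC=C1 | starting material
2 | but-3-en-1-ylmagnesium bromide | C=CCC[Mg]Br | starting material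
3 | (S)-4-(but-3-en-1-yl)dihydrofuran-2(3H)-one | O=C1OC[C@@H](CCC=C)C1 | intermediate
4 | 2-(2-bromoethyl)-2-methyl-1,3-dioxolane | CC1(CCBr)OCCO1 | starting material
5 | (3S,4S)-4-(but-3-en-1-yl)-3-[2-(2-methyl-1,3-dioxolan-2-yl)ethyl]dihydrofuran-2(3H)-one | O=C1OC[C@@H](CCC=C)[C@@H]1CCC1(C)OCCO1 | intermediate
6 | (3R,4S)-4-(but-3-en-1-yl)-3-methyl-3-[2-(2-methyl-1,3-dioxolan-2-yl)ethyl]dihydrofuran-2(3H)-one | O=C1OC[C@@H](CCC=C)[C@@]1(C)CCC1(C)OCCO1 | intermediate
7 | (3R,4S)-4-(but-3-en-1-yl)-3-methyl-3-[2-(2-methyl-1,3-dioxolan-2-yl)ethyl]tetrahydrofuran-2-ol (lactol, anomer mixture) | OC1OC[C@@H](CCC=C)[C@@]1(C)CCC1(C)OCCO1 | intermediate (not isolated)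
8 | (2S,3R)-2-(but-3-en-1-yl)-3-ethynyl-3-methyl-5-(2-methyl-1,3-dioxolan-2-yl)pentan-1-ol | OC[C@@H](CCC=C)[C@@](C#C)(C)CCC1(C)OCCO1 | intermediate
9 | (2S,3R)-2-(but-3-en-1-yl)-3-ethynyl-3-methyl-6-oxoheptanoic acid | OC(=O)[C@@H](CCC=C)[C@@](C#C)(C)CCC(C)=O | intermediate
10 | tert-butyl (2S,3R)-2-(but-3-en-1-yl)-3-ethynyl-3-methyl-6-oxoheptanoate | CC(C)(C)OC(=O)[C@@H](CCC=C)[C@@](C#C)(C)CCC(C)=O | intermediate
11 | tert-butyl (2S,3R)-2-(but-3-en-1-yl)-6-[(tert-butyldimethylsilyl)oxy]-3-ethynyl-3-methylhept-6-enoate | CC(C)(C)OC(=O)[C@@H](CCC=C)[C@@](C#C)(C)CCC(=C)O[Si](C)(C)C(C)(C)C | intermediate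
12 | tert-butyl (1S,8aR)-6-[(tert-butyldimethylsilyl)oxy]-8a-methyl-1,2,3,7,8,8a-hexahydronaphthalene-1-carboxylate | C1C[C@@]2(C)C(=CCC[C@@H]2C(=O)OC(C)(C)C)C=C1O[Si](C)(C)C(C)(C)C | intermediate
13 | tert-butyl (1S,4R,8aR)-4-hydroxy-8a-methyl-6-oxo-1,2,3,4,6,7,8,8a-octahydronaphthalene-1-carboxylate | C1C[C@@]2(C)C(=CC1=O)[C@H](O)CC[C@@H]2C(=O)OC(C)(C)C | intermediate
14 | (S)-3-bromo-2-methylpropan-1-ol | OC[C@H](C)CBr | starting material
15 | propylmagnesium chloride | CCC[Mg]Cl | starting material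
16 | (R)-2-methylhexan-1-ol | OC[C@H](C)CCCC | intermediate
17 | (R)-2-methylhexanal | O=C[C@H](C)CCCC | intermediate (not isolated)
18 | ethyl (2E,4R)-2,4-dimethyloct-2-enoate | CCOC(=O)/C(C)=C/[C@H](C)CCCC | intermediate
19 | (2E,4R)-2,4-dimethyloct-2-enoic acid | OC(=O)/C(C)=C/[C@H](C)CCCC | intermediate
20 | (2E,4R)-2,4-dimethyloct-2-enoic 2,4,6-trichlorobenzoic anhydride | O=C(OC(=O)/C(C)=C/[C@H](C)CCCC)c1c(Cl)cc(Cl)cc1Cl | intermediate (not isolated)
21 | tert-butyl (1S,4R,8aR)-4-{[(2E,4R)-2,4-dimethyloct-2-enoyl]oxy}-8a-methyl-6-oxo-1,2,3,4,6,7,8,8a-octahydronaphthalene-1-carboxylate | C1C[C@@]2(C)C(=CC1=O)[C@H](OC(=O)/C(C)=C/[C@H](C)CCCC)CC[C@@H]2C(=O)OC(C)(C)C | intermediate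
22 | tert-butyl (1S,4R,7R,8aR)-4-{[(2E,4R)-2,4-dimethyloct-2-enoyl]oxy}-8a-methyl-6-oxo-7-(prop-2-en-1-yl)-1,2,3,4,6,7,8,8a-octahydronaphthalene-1-carboxylate | C=CC[C@@H]1C[C@@]2(C)C(=CC1=O)[C@H](OC(=O)/C(C)=C/[C@H](C)CCCC)CC[C@@H]2C(=O)OC(C)(C)C | intermediate
23 | (1S,4R,7R,8aR)-4-{[(2E,4R)-2,4-dimethyloct-2-enoyl]oxy}-8a-methyl-6-oxo-7-(prop-2-en-1-yl)-1,2,3,4,6,7,8,8a-octahydronaphthalene-1-carboxylic acid | C=CC[C@@H]1C[C@@]2(C)C(=CC1=O)[C@H](OC(=O)/C(C)=C/[C@H](C)CCCC)CC[C@@H]2C(=O)O | intermediate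
24 | (1S,4R,7S,8aR)-4-{[(2E,4R)-2,4-dimethyloct-2-enoyl]oxy}-8a-methyl-6-oxo-7-(2-oxoethyl)-1,2,3,4,6,7,8,8a-octahydronaphthalene-1-carboxylic acid | O=CC[C@@H]1C[C@@]2(C)C(=CC1=O)[C@H](OC(=O)/C(C)=C/[C@H](C)CCCC)CC[C@@H]2C(=O)O | intermediate
25 | (1S,4R,7S,8aR)-4-{[(2E,4R)-2,4-dimethyloct-2-enoyl]oxy}-8a-methyl-6-oxo-7-(3-oxoprop-1-en-2-yl)-1,2,3,4,6,7,8,8a-octahydronaphthalene-1-carboxylic acid | C=C(C=O)[C@@H]1C[C@@]2(C)C(=CC1=O)[C@H](OC(=O)/C(C)=C/[C@H](C)CCCC)CC[C@@H]2C(=O)O | target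

**Step count**
Total: 17 steps. Longest linear sequence: 14 steps (steps 1–9, then 13–17); the acid 19 is made in a 3-step branch (steps 10–12) and joins at step 13.

**Steps most likely to fail, with fallbacks**

Step 8 (two-ring metathesis cascade). The vinylcarbene formed after the first ring closure may not engage the hindered, electron-rich silyl enol ether, leaving a ring A diene or oligomers. The fallback builds the rings one at a time and sets out from 10. Ene–yne ring-closing metathesis under ethene (second-generation Grubbs catalyst RuCl2(=CHPh)(H2IMes)(PCy3), C2H4 1 atm, CH2Cl2, 40 °C) closes ring A alone and gives tert-butyl (1S,2R)-3-ethenyl-2-methyl-2-(3-oxobutyl)cyclohex-3-ene-1-carboxylate F1. Kinetic silylation (KN(SiMe3)2, t-BuMe2SiCl, THF, −78 °C) gives tert-butyl (1S,2R)-2-{3-[(tert-butyldimethylsilyl)oxy]but-3-en-1-yl}-3-ethenyl-2-methylcyclohex-3-ene-1-carboxylate F2. A separate diene/enol ether ring-closing metathesis (second-generation Hoveyda–Grubbs catalyst RuCl2(=CH-C6H4-2-O-i-Pr)(H2IMes), toluene, 80 °C) then closes ring B and comes back to the route at 12.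

Step 9 (γ-oxidation). The peracid may attack C9 instead of C1, or deliver the 1α alcohol. The fallback sets out from 12. Kinetic protodesilylation (Bu4NF, AcOH, THF, −78 °C; α-protonation of the dienolate) gives the deconjugated ketone tert-butyl (1S,8aR)-8a-methyl-6-oxo-1,2,3,5,6,7,8,8a-octahydronaphthalene-1-carboxylate F3. Epoxidation with m-CPBA from the face opposite the angular methyl gives tert-butyl (1S,4S,4aR,8aR)-4,4a-epoxy-8a-methyl-6-oxodecahydronaphthalene-1-carboxylate F4. Et3N-induced E1cB opening gives the 1α alcohol tert-butyl (1S,4S,8aR)-4-hydroxy-8a-methyl-6-oxo-1,2,3,4,6,7,8,8a-octahydronaphthalene-1-carboxylate F5. Mitsunobu esterification of F5 with 19 (PPh3, diisopropyl azodicarboxylate, THF) inverts C1 and comes back to the route at 21, bypassing 13.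

Step 1 (asymmetric conjugate addition). Butenolides are poor substrates for copper/Grignard additions, so the ee may be low and 1,2-addition may compete. The fallback uses the chiral pool instead of 1 and 2. (S)-Epichlorohydrin and diethyl malonate (NaOEt, EtOH, reflux) give ethyl (1R,5S)-2-oxo-3-oxabicyclo[3.1.0]hexane-1-carboxylate F6. Homoconjugate opening of the cyclopropane with allylmagnesium bromide (CuBr·SMe2 cat., THF, −30 °C) gives ethyl (3R,4S)-4-(but-3-en-1-yl)-2-oxotetrahydrofuran-3-carboxylate F7. Krapcho dealkoxycarbonylation (LiCl, DMSO–H2O, 140 °C) comes back to the route at 3.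

**Further compounds**
F1 | step 8 | tert-butyl (1S,2R)-3-ethenyl-2-methyl-2-(3-oxobutyl)cyclohex-3-ene-1-carboxylate | CC(=O)CC[C@@]1(C)C(C=C)=CCC[C@@H]1C(=O)OC(C)(C)C
F2 | step 8 | tert-butyl (1S,2R)-2-{3-[(tert-butyldimethylsilyl)oxy]but-3-en-1-yl}-3-ethenyl-2-methylcyclohex-3-ene-1-carboxylate | C=C(O[Si](C)(C)C(C)(C)C)CC[C@@]1(C)C(C=C)=CCC[C@@H]1C(=O)OC(C)(C)C
F3 | step 9 | tert-butyl (1S,8aR)-8a-methyl-6-oxo-1,2,3,5,6,7,8,8a-octahydronaphthalene-1-carboxylate | C1C[C@@]2(C)C(=CCC[C@@H]2C(=O)OC(C)(C)C)CC1=O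
F4 | step 9 | tert-butyl (1S,4S,4aR,8aR)-4,4a-epoxy-8a-methyl-6-oxodecahydronaphthalene-1-carboxylate | C1C[C@@]2(C)[C@@]3(CC1=O)O[C@H]3CC[C@@H]2C(=O)OC(C)(C)C
F5 | step 9 | tert-butyl (1S,4S,8aR)-4-hydroxy-8a-methyl-6-oxo-1,2,3,4,6,7,8,8a-octahydronaphthalene-1-carboxylate | C1C[C@@]2(C)C(=CC1=O)[C@@H](O)CC[C@@H]2C(=O)OC(C)(C)C
F6 | step 1 | ethyl (1R,5S)-2-oxo-3-oxabicyclo[3.1.0]hexane-1-carboxylate | O=C1OC[C@H]2C[C@@]12C(=O)OCC
F7 | step 1 | ethyl (3R,4S)-4-(but-3-en-1-yl)-2-oxotetrahydrofuran-3-carboxylate | O=C1OC[C@@H](CCC=C)[C@@H]1C(=O)OCC
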